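If each mole of substrate, the limiting reagent, is booked, a plateau below the charge needs an entry beside target and unreacted substrate: loss.

in all of them: substrate 0.42 M

| run | free catalyst | remark | time |
|---|---|---|---|
| south-west | 0.14 mM | run made earlier |  |
| north-east | 0.75 mM | run made earlier |  |
| red | 0.12 mM |  | 10 h |
| violet | 0.50 mM |  | 10 h |

- south-west (time / h: target / %): 0.667: 30.1; 2.00: 62.4; 3.00: 74.6; 5.00: 83.8; 8.00: 87.5
- north-east (time / h: target / %): 0.500: 73.1; 1.00: 92.7; 2.00: 99.1; 4.00: 96.5; 8.00: 96.5

(scatter of a reading: 1 percentage point)

- which one finishes higher in amount of target, in percent of the substrate charged ("neither" within 2 percentage points) (red / violet / neither)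
- amount of target at the end, in percent of the substrate charged, red
- amount of target at the end, in percent of the substrate charged, violet



The ledger opens on the south-west run. Its first reading gives a first-order constant of 0.537 h⁻¹, so about 1.36 % of the substrate is reckoned unreacted at 8.00 h. Target reads 87.5 %, which leaves a lost share of 11.1 %.

The north-east run has 5.36 times the catalyst and, from its first reading, a constant 4.89 times as large, so the target path scales roughly with catalyst. This reckoning supposes that the loss uses no catalyst. At one substrate charge, a small lost share then falls in inverse proportion to the catalyst charge. The south-west share times its 0.14 mM gives 0.0156 mM. This lost share times catalyst charge is the loss number.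

As a check, it predicts 2.08 % lost in the north-east run. That run's last 3 readings average 2.63 % lost, each reading being good to 1 percentage point.

Red books 13.0 % lost and 1.00 % unreacted, so the ledger gives its target as 86.0 %. Violet books 3.12 % lost and hardly any unreacted, so the ledger gives its target as 96.9 %.

The forecast names violet, with 84 % for red and 97 % for violet. Its grounds differ from this ledger: “A common equilibrium cannot explain different plateaus, so the catalyst is dying”. For red, the ledger stands 2 points higher.

Red gives 87.0 % and violet 96.6 %, so violet finishes higher, as forecast.

    substrate + free catalyst → catalyst intermediate (k = 1.09 M⁻¹ s⁻¹)
    2 substrate → self-condensation product (k = 4.40 × 10⁻⁵ M⁻¹ s⁻¹)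
    catalyst intermediate ⇌ free catalyst + target (K = 17.0 M, k = 11.3 s⁻¹)

At 10.0 h, red holds 97.9 % of its catalyst free and 2.13 % as catalyst intermediate, and its loss entry is self-condensation product. The loss number booked 13.0 % for red, against 12.3 % of self-condensation product in that flask, and 3.12 % for violet, against 3.35 %.

In the scheme, the loss step is second order in substrate and the step from substrate to catalyst intermediate first order, so the ledger takes the loss number in proportion to the substrate charge. Red's neighbour with 0.10 M of substrate then has a loss number of 0.00371 mM, which books 3.09 % lost and, with 1.00 % unreacted, 95.9 % target. That neighbour computes to 95.9 % target, 3.25 % self-condensation product and 0.87 % substrate.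

The readings were computed with constants of no real substance; noise was put on by code.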